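**Plan**

- **Cuts.** The retrosynthesis first cuts the linker bond C7–C11, seen as a C7=C11 alkene joining a dioxane aldehyde to an ent-drimenyl sulfone. It then cuts C1–C2 of the propanoate arm and rejoins C2 and C7 as a C=C bond. Last, it cuts both ring C–O bonds (O–C3 and O–C6), which leads to 1,3-dimethylcyclohexa-1,3-diene and O2.
- **Enabling feature.** In the 1,2-dioxane ring (O1, O2, C3, C4, C5, C6) the propanoate arm on C3 and the linker arm on C6 lie on the same face. Tying C2 to C7 therefore turns the ring into a 2,3-dioxabicyclo[2.2.2]oct-5-ene. O1–O2 is its peroxide bridge, C4–C5 its ethano bridge and C2=C7 its etheno bridge.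
- **Forward order.** The dioxane ring closes first (step 3), and the carbocycle around it is opened (step 4). The acetyl arm is grown into the methyl propanoate (steps 6–9). Rings A and B of the decalin form together from farnesol (step 11). The halves are joined in step 16 and the new alkene is saturated in step 17.
- **Stereochemistry.** C3/C6 cis comes from the suprafacial cycloaddition, and its absolute sense from separating (R,R)-hydrobenzoin acetals (step 5). C2 comes from anti-selective 9-BBN hydroboration next to C3 (step 7). C5/C9/C10 relative configuration comes from chair–chair folding of the E,E-triene, and its absolute sense from a camphanate resolution (step 12).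

Key step: step 3

**Remark on the chemistry.** C1–C7 follow the target: C1 is the ester carbon, C2 its α-carbon, C3–C6 the dioxane carbons and C7 the linker carbon on C6. The decalin carries drimane numbers, with C11 the linker carbon on C9. Racemic intermediates are drawn as the enantiomer that leads to the target.

Step 1
Reactants: 1 3-methylcyclohex-2-en-1-one
Product: 2 (±)-1,3-dimethylcyclohex-2-en-1-ol
Conditions: MeLi, Et2O, −78 → 0 °C; H2O
Reagents that add atoms: methyllithium, [Li]C
Why: 1,2-Addition of the hard organolithium to the enone carbonyl should give the tertiary allylic alcohol, whose racemic stereocentre is erased in step 2.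

Step 2
Reactants: 2 (±)-1,3-dimethylcyclohex-2-en-1-ol
Product: 3 1,3-dimethylcyclohexa-1,3-diene
Conditions: p-TsOH·H2O (cat.), pentane, rt; distillation
Reagents that add atoms: none
Why: Acid-catalysed E1 dehydration passes through the symmetrical 1,3-dimethylcyclohexenyl cation, and reversible protonation funnels double-bond isomers to the conjugated endocyclic diene with two trisubstituted alkenes.

Step 3
Reactants: 3 1,3-dimethylcyclohexa-1,3-diene; 4 dioxygen
Product: 5 rac-(1R,4S)-1,5-dimethyl-2,3-dioxabicyclo[2.2.2]oct-5-ene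
Conditions: O2, 5,10,15,20-tetraphenylporphyrin (cat.), visible light, CH2Cl2, −20 °C
Reagents that add atoms: dioxygen (compound 4), O=O
Why: Sensitised singlet oxygen adds to the ring-locked s-cis diene of 3 in a concerted suprafacial [4π+2π] cycloaddition that forms O–C6 (diene C1) and O–C3 (diene C4) in one event. The closest known case is the photooxygenation of α-terpinene to ascaridole, likewise a 1,4-bridging of an alkylated cyclohexa-1,3-diene. The one new ring closes by cycloaddition: the O–O unit spans the diene termini, so the saturated 1,2-dioxane perimeter (O1, O2, C3, C4, C5, C6) and the dihydrodioxine perimeter through the etheno bridge arise together inside a [2.2.2] bicycle. The two new stereocentres, the methyl-bearing bridgehead (C6) and the CH bridgehead (C3), are locked to each other because both oxygens must reach the same ring face, while the faces of achiral 3 are enantiotopic, so 5 forms as a racemate whose absolute sense is settled in step 5. The step needs periselectivity for [4+2] over the ene reaction at the allylic C–H bonds, which the planar s-cis geometry, the two donor methyl groups, the low temperature and the non-polar solvent should secure, and regiochemistry is no issue because dioxygen is symmetrical.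

Step 4
Reactants: 5 rac-(1R,4S)-1,5-dimethyl-2,3-dioxabicyclo[2.2.2]oct-5-ene
Product: 7 rac-(3S,6R)-3-acetyl-6-formyl-6-methyl-1,2-dioxane (acetyl and formyl cis), via secondary ozonide 6 (not isolated)
Conditions: O3, CH2Cl2, −78 °C; then Me2S, −78 °C → rt
Reagents that add atoms: ozone, [O-][O+]=O
Why: Ozonolysis (Criegee mechanism) of the electron-rich trisubstituted etheno bridge is a known cleavage of 2,3-dioxabicyclo[2.2.2]oct-5-enes, the dialkyl peroxide is inert to ozone and Me2S, and since no bond at C3 or C6 is touched the two carbonyl arms stay cis.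

Step 5
Reactants: 7 rac-(3S,6R)-3-acetyl-6-formyl-6-methyl-1,2-dioxane; 8 (R,R)-hydrobenzoin
Product: 9 (3S,6R)-3-acetyl-6-[(4R,5R)-4,5-diphenyl-1,3-dioxolan-2-yl]-6-methyl-1,2-dioxane
Conditions: camphorsulfonic acid (cat.), 4 Å molecular sieves, CH2Cl2, rt; separation of the two acetals by chromatography and crystallisation
Reagents that add atoms: (R,R)-hydrobenzoin (compound 8), O[C@H](c1ccccc1)[C@H](O)c1ccccc1
Why: Acid-catalysed acetalisation picks the aldehyde over the methyl ketone, and because the diol is C2-symmetric the acetal carbon is not stereogenic, so the racemate gives exactly two diastereomers that are parted as in a classical resolution through covalent derivatives, the configuration to be secured by X-ray analysis.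

Step 6
Reactants: 9 (3S,6R)-3-acetyl-6-[(4R,5R)-4,5-diphenyl-1,3-dioxolan-2-yl]-6-methyl-1,2-dioxane
Product: 11 (3S,6R)-6-[(4R,5R)-4,5-diphenyl-1,3-dioxolan-2-yl]-6-methyl-3-(prop-1-en-2-yl)-1,2-dioxane, via β-hydroxysilane 10 (not isolated)
Conditions: Me3SiCH2Li, CeCl3, THF, −78 °C; then aq. HF, MeCN, 0 °C
Reagents that add atoms: (trimethylsilyl)methyllithium, [Li]C[Si](C)(C)C
Why: Peterson olefination in which the weakly basic organocerium reagent should add to the enolisable ketone faster than it removes the C3 proton or attacks O–O, after which acid-induced elimination of the β-hydroxysilane gives the 1,1-disubstituted alkene regiospecifically without touching C3.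

Step 7
Reactants: 11 (3S,6R)-6-[(4R,5R)-4,5-diphenyl-1,3-dioxolan-2-yl]-6-methyl-3-(prop-1-en-2-yl)-1,2-dioxane
Product: 13 (2R)-2-{(3S,6R)-6-[(4R,5R)-4,5-diphenyl-1,3-dioxolan-2-yl]-6-methyl-1,2-dioxan-3-yl}propan-1-ol, via B-alkyl-9-BBN adduct 12 (not isolated)
Conditions: 9-BBN, THF, 0 °C → rt; then NaBO3·4H2O, THF/H2O, rt
Reagents that add atoms: sodium perborate, [Na+].[O-]OB=O
Why: Hydroboration–oxidation in which 9-BBN places boron on the terminal carbon and, as is usual for 2-substituted allylic ethers, attacks the face that gives the anti 2-methyl-3-oxy relationship, which sets C2, while the mild perborate work-up spares the dioxane and any syn isomer is removed by chromatography.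

Step 8
Reactants: 13 (2R)-2-{(3S,6R)-6-[(4R,5R)-4,5-diphenyl-1,3-dioxolan-2-yl]-6-methyl-1,2-dioxan-3-yl}propan-1-ol
Product: 15 (2S)-2-{(3S,6R)-6-[(4R,5R)-4,5-diphenyl-1,3-dioxolan-2-yl]-6-methyl-1,2-dioxan-3-yl}propanoic acid, via aldehyde 14 (not isolated)
Conditions: TEMPO (cat.), PhI(OAc)2, MeCN/H2O, rt
Reagents that add atoms: water, O
Why: Oxoammonium-mediated oxidation runs through the aldehyde hydrate to the acid under weakly acidic conditions, so C2 should not epimerise and the β-peroxy group should not be eliminated (the descriptor at C2 changes only because the priorities change).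

Step 9
Reactants: 15 (2S)-2-{(3S,6R)-6-[(4R,5R)-4,5-diphenyl-1,3-dioxolan-2-yl]-6-methyl-1,2-dioxan-3-yl}propanoic acid
Product: 16 methyl (2S)-2-{(3S,6R)-6-[(4R,5R)-4,5-diphenyl-1,3-dioxolan-2-yl]-6-methyl-1,2-dioxan-3-yl}propanoate
Conditions: Me3SiCHN2, toluene/MeOH, 0 °C
Reagents that add atoms: (trimethylsilyl)diazomethane, C[Si](C)(C)C=[N+]=[N-]
Why: O-Methylation of the carboxylic acid with a diazoalkane needs no base, which avoids retro-oxa-Michael opening of the β-peroxy ester.

Step 10
Reactants: 16 methyl (2S)-2-{(3S,6R)-6-[(4R,5R)-4,5-diphenyl-1,3-dioxolan-2-yl]-6-methyl-1,2-dioxan-3-yl}propanoate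
Product: 17 methyl (2S)-2-[(3S,6R)-6-formyl-6-methyl-1,2-dioxan-3-yl]propanoate
Conditions: CF3CO2H/H2O, CH2Cl2, 0 °C → rt
Reagents that add atoms: water, O
Why: Acid hydrolysis of the acetal is compatible with the acid-stable dioxane and methyl ester, and the liberated aldehyde sits on quaternary C6 and therefore cannot epimerise or enolise.

Step 11
Reactants: 18 (2E,6E)-farnesol
Product: 19 (±)-drimenol
Conditions: FSO3H, 2-nitropropane, −78 °C; Et3N quench
Reagents that add atoms: none
Why: Superacid-induced cationic polyene cyclisation, known for this substrate, protonates the terminal alkene, closes rings A and B through a chair–chair fold with anti addition across both E-alkenes (trans ring fusion at C5/C10, equatorial C11 on C9) and ends by proton loss from C7.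

Step 12
Reactants: 19 (±)-drimenol; 20 (1S)-(−)-camphanic chloride
Product: 21 ent-drimenyl (1S)-camphanate, (1R,4aR,8aR) in the decalin
Conditions: Et3N, DMAP (cat.), CH2Cl2, 0 °C → rt; fractional crystallisation and chromatography
Reagents that add atoms: (1S)-(−)-camphanic chloride (compound 20), ClC(=O)[C@@]12CC[C@@](C)(C(=O)O1)C2(C)C
Why: Acylation of the primary alcohol with an enantiopure acid chloride that cannot racemise gives two diastereomeric esters, which are separated in a classical resolution that fixes the absolute sense of C5, C9 and C10.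

Step 13
Reactants: 21 ent-drimenyl (1S)-camphanate
Product: 22 (+)-drimenol (ent-drimenol), (1R,4aR,8aR)
Conditions: KOH, MeOH/H2O, reflux; then aq. HCl
Reagents that add atoms: none
Why: Ester saponification by acyl–oxygen cleavage releases the alcohol without touching any stereocentre or the trisubstituted alkene.

Step 14
Reactants: 22 (+)-drimenol; 23 1-phenyl-1H-tetrazole-5-thiol
Product: 24 5-{[(1R,4aR,8aR)-2,5,5,8a-tetramethyl-1,4,4a,5,6,7,8,8a-octahydronaphthalen-1-yl]methylsulfanyl}-1-phenyl-1H-tetrazole
Conditions: PPh3, DIAD, THF, 0 °C → rt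
Reagents that add atoms: 1-phenyl-1H-tetrazole-5-thiol (compound 23), Sc1nnnn1-c1ccccc1
Why: Mitsunobu thioetherification displaces the activated primary C11 oxygen with the soft, acidic thiol in an SN2 step at a non-stereogenic carbon.

Step 15
Reactants: 24 ent-drimenyl phenyltetrazolyl sulfide
Product: 25 5-{[(1R,4aR,8aR)-2,5,5,8a-tetramethyl-1,4,4a,5,6,7,8,8a-octahydronaphthalen-1-yl]methylsulfonyl}-1-phenyl-1H-tetrazole
Conditions: 30 % H2O2, (NH4)6Mo7O24·4H2O (cat.), EtOH, 0 °C → rt
Reagents that add atoms: hydrogen peroxide, OO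
Why: Molybdate-catalysed peroxide oxidation takes sulfides to sulfones much faster than it epoxidises a hindered trisubstituted alkene.

Step 16
Reactants: 25 ent-drimenyl phenyltetrazolyl sulfone; 17 methyl (2S)-2-[(3S,6R)-6-formyl-6-methyl-1,2-dioxan-3-yl]propanoate
Product: 27 methyl (2S)-2-[(3S,6R)-6-methyl-6-{(E)-2-[(1R,4aR,8aR)-2,5,5,8a-tetramethyl-1,4,4a,5,6,7,8,8a-octahydronaphthalen-1-yl]ethenyl}-1,2-dioxan-3-yl]propanoate, via potassiated sulfone 26 (not isolated)
Conditions: 25, KN(SiMe3)2 (slightly less than 1 equiv), DME, −78 °C; then 17, −78 °C → rt; aq. NH4Cl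
Reagents that add atoms: none
Why: Julia–Kocienski olefination in which the pre-formed carbanion adds to the non-enolisable aldehyde and Smiles transfer of the tetrazole with loss of SO2 forms C7=C11 (E expected, geometry irrelevant because it is reduced next), while the absence of free base at low temperature spares the ester α-proton and the peroxide and no stereocentre is touched.

Step 17
Reactants: 27 E-alkene
Product: 28 methyl (2S)-2-[(3S,6S)-6-methyl-6-{2-[(1R,4aR,8aR)-2,5,5,8a-tetramethyl-1,4,4a,5,6,7,8,8a-octahydronaphthalen-1-yl]ethyl}-1,2-dioxan-3-yl]propanoate (CNP0124238.1)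
Conditions: KO2CN=NCO2K, AcOH, CH2Cl2/MeOH, 0 °C → rt, repeated charges
Reagents that add atoms: none
Why: Diimide reduction delivers H2 in a concerted way to the 1,2-disubstituted alkene far faster than to the trisubstituted ring alkene and leaves O–O bonds intact, as known from the saturation of unsaturated endoperoxides (the C6 descriptor changes from R to S by priority only).

**Compound list**

1 | 3-methylcyclohex-2-en-1-one | CC1=CC(=O)CCC1 | starting material
2 | (±)-1,3-dimethylcyclohex-2-en-1-ol | CC1=CC(C)(O)CCC1 | intermediate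
3 | 1,3-dimethylcyclohexa-1,3-diene | CC1=CC(C)=CCC1 | intermediate
4 | dioxygen (used as photosensitised singlet oxygen) | O=O | starting material
5 | rac-(1R,4S)-1,5-dimethyl-2,3-dioxabicyclo[2.2.2]oct-5-ene (needed enantiomer drawn) | CC1=C[C@@]2(C)CC[C@@H]1OO2 | intermediate
6 | secondary ozonide of 5, 1,2,4-trioxolane spanning C2 and C7 (racemic, not isolated) | CC2(OOC3O2)[C@@H]1CC[C@@]3(C)OO1 | intermediate
7 | rac-(3S,6R)-3-acetyl-6-formyl-6-methyl-1,2-dioxane, arms cis (needed enantiomer drawn) | CC(=O)[C@@H]1CC[C@](C)(C=O)OO1 | intermediate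
8 | (R,R)-hydrobenzoin, (1R,2R)-1,2-diphenylethane-1,2-diol | O[C@H](c1ccccc1)[C@H](O)c1ccccc1 | starting material
9 | (3S,6R)-3-acetyl-6-[(4R,5R)-4,5-diphenyl-1,3-dioxolan-2-yl]-6-methyl-1,2-dioxane | CC(=O)[C@@H]1CC[C@](C)(C2O[C@H](c3ccccc3)[C@@H](c3ccccc3)O2)OO1 | intermediate
10 | β-hydroxysilane, 2-{(3S,6R)-6-[(4R,5R)-4,5-diphenyl-1,3-dioxolan-2-yl]-6-methyl-1,2-dioxan-3-yl}-1-(trimethylsilyl)propan-2-ol, carbinol epimers (not isolated) | C[Si](C)(C)CC(C)(O)[C@@H]1CC[C@](C)(C2O[C@H](c3ccccc3)[C@@H](c3ccccc3)O2)OO1 | intermediate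
11 | (3S,6R)-6-[(4R,5R)-4,5-diphenyl-1,3-dioxolan-2-yl]-6-methyl-3-(prop-1-en-2-yl)-1,2-dioxane | CC(=C)[C@@H]1CC[C@](C)(C2O[C@H](c3ccccc3)[C@@H](c3ccccc3)O2)OO1 | intermediate
12 | B-alkyl-9-BBN adduct, boron on C1, (2R,3S,6R) (not isolated) | C1CC2CCCC(C1)B2C[C@@H](C)[C@@H]1CC[C@](C)(C2O[C@H](c3ccccc3)[C@@H](c3ccccc3)O2)OO1 | intermediate
13 | (2R)-2-{(3S,6R)-6-[(4R,5R)-4,5-diphenyl-1,3-dioxolan-2-yl]-6-methyl-1,2-dioxan-3-yl}propan-1-ol | OC[C@@H](C)[C@@H]1CC[C@](C)(C2O[C@H](c3ccccc3)[C@@H](c3ccccc3)O2)OO1 | intermediate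
14 | (2S)-2-{(3S,6R)-6-[(4R,5R)-4,5-diphenyl-1,3-dioxolan-2-yl]-6-methyl-1,2-dioxan-3-yl}propanal (not isolated) | O=C[C@@H](C)[C@@H]1CC[C@](C)(C2O[C@H](c3ccccc3)[C@@H](c3ccccc3)O2)OO1 | intermediate
15 | (2S)-2-{(3S,6R)-6-[(4R,5R)-4,5-diphenyl-1,3-dioxolan-2-yl]-6-methyl-1,2-dioxan-3-yl}propanoic acid | OC(=O)[C@@H](C)[C@@H]1CC[C@](C)(C2O[C@H](c3ccccc3)[C@@H](c3ccccc3)O2)OO1 | intermediate
16 | methyl (2S)-2-{(3S,6R)-6-[(4R,5R)-4,5-diphenyl-1,3-dioxolan-2-yl]-6-methyl-1,2-dioxan-3-yl}propanoate | COC(=O)[C@@H](C)[C@@H]1CC[C@](C)(C2O[C@H](c3ccccc3)[C@@H](c3ccccc3)O2)OO1 | intermediate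
17 | methyl (2S)-2-[(3S,6R)-6-formyl-6-methyl-1,2-dioxan-3-yl]propanoate | COC(=O)[C@@H](C)[C@@H]1CC[C@](C)(C=O)OO1 | intermediate
18 | (2E,6E)-farnesol | CC(C)=CCC/C(C)=C/CC/C(C)=C/CO | starting material
19 | (±)-drimenol (needed enantiomer drawn) | OC[C@@H]1C(C)=CC[C@@H]2C(C)(C)CCC[C@@]12C | intermediate
20 | (1S)-(−)-camphanic chloride, (1S,4R)-4,7,7-trimethyl-3-oxo-2-oxabicyclo[2.2.1]heptane-1-carbonyl chloride | ClC(=O)[C@@]12CC[C@@](C)(C(=O)O1)C2(C)C | starting material
21 | ent-drimenyl (1S)-camphanate | O=C(OC[C@@H]1C(C)=CC[C@@H]2C(C)(C)CCC[C@@]12C)[C@@]12CC[C@@](C)(C(=O)O1)C2(C)C | intermediate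
22 | (+)-drimenol (ent-drimenol), [(1R,4aR,8aR)-2,5,5,8a-tetramethyl-1,4,4a,5,6,7,8,8a-octahydronaphthalen-1-yl]methanol | OC[C@@H]1C(C)=CC[C@@H]2C(C)(C)CCC[C@@]12C | intermediate
23 | 1-phenyl-1H-tetrazole-5-thiol | Sc1nnnn1-c1ccccc1 | starting material
24 | ent-drimenyl 1-phenyl-1H-tetrazol-5-yl sulfide | C(Sc1nnnn1-c1ccccc1)[C@@H]1C(C)=CC[C@@H]2C(C)(C)CCC[C@@]12C | intermediate
25 | ent-drimenyl 1-phenyl-1H-tetrazol-5-yl sulfone | C(S(=O)(=O)c1nnnn1-c1ccccc1)[C@@H]1C(C)=CC[C@@H]2C(C)(C)CCC[C@@]12C | intermediate
26 | potassium salt of the C11 carbanion of 25 (not isolated) | [K+].[CH-](S(=O)(=O)c1nnnn1-c1ccccc1)[C@@H]1C(C)=CC[C@@H]2C(C)(C)CCC[C@@]12C | intermediate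
27 | methyl (2S)-2-[(3S,6R)-6-methyl-6-{(E)-2-[(1R,4aR,8aR)-2,5,5,8a-tetramethyl-1,4,4a,5,6,7,8,8a-octahydronaphthalen-1-yl]ethenyl}-1,2-dioxan-3-yl]propanoate | COC(=O)[C@@H](C)[C@@H]1CC[C@](C)(/C=C/[C@@H]2C(C)=CC[C@@H]3C(C)(C)CCC[C@@]23C)OO1 | intermediate
28 | methyl (2S)-2-[(3S,6S)-6-methyl-6-{2-[(1R,4aR,8aR)-2,5,5,8a-tetramethyl-1,4,4a,5,6,7,8,8a-octahydronaphthalen-1-yl]ethyl}-1,2-dioxan-3-yl]propanoate | COC(=O)[C@@H](C)[C@@H]1CC[C@](C)(CC[C@@H]2C(C)=CC[C@@H]3C(C)(C)CCC[C@@]23C)OO1 | target

**Step count**

- Total step count: 17.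
- Longest linear sequence: 12 (steps 1–10, 16, 17).
- The decalin branch (steps 11–15) has 5 steps and joins the main line at step 16.

**Steps most likely to fail**

**Step 16 (union).**
- What may go wrong: the congested C11 carbanion may add only slowly to the aldehyde on quaternary C6. The β-peroxy alkoxide adduct may collapse by C6–C7/O–O fragmentation before the Smiles rearrangement. Stray base may open the ring by retro-oxa-Michael elimination across C2–C3.
- Route of the fallback: it sets out from 22 and 17 and comes back at 27. It replaces the one-pot olefination by addition followed by dehydration.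
- Alcohol 22 is converted with I2, PPh3 and imidazole into ent-drimenyl iodide F1.
- Lithium–iodine exchange with t-BuLi in Et2O/pentane at −78 °C gives the much slimmer nucleophile ent-drimenyllithium F2.
- This is added at −78 °C to 17, where the aldehyde reacts before the ester, to give the C7 carbinol F3 as an epimer mixture.
- Dehydration with Ph2S[OC(CF3)2Ph]2 in CH2Cl2 can only run toward C11, because C6 is quaternary, and delivers 27.

**Step 6 (methylenation of the α-peroxy ketone).**
- What may go wrong: the C3 proton lies between the carbonyl group and a peroxide oxygen. Deprotonation would lead to O–O heterolysis of the Kornblum–DeLaMare type or to epimerisation at C3. The organometallic may also attack the O–O bond.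
- Route of the fallback: it sets out from 9 and comes back at 11. It swaps the addition–elimination sequence for a non-basic carbonyl/metal-alkylidene exchange.
- Ketone 9 is treated with Cp2Ti(µ-CH2)(µ-Cl)AlMe2 and a little pyridine in toluene/THF at −40 → 0 °C. A [2+2]/cycloreversion then gives 11 directly.
- This detour makes no new compound (F0).

**Step 5 (resolution).**
- What may go wrong: the two acetals may differ too little in chromatographic and crystallisation behaviour. Prolonged acid contact may enolise the ketone toward C3 and erode the cis relationship.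
- Route of the fallback: it sets out from 5 and comes back at 9.
- Racemic 5 is separated into its enantiomers by preparative chromatography on a polysaccharide-based chiral stationary phase.
- The (1R,4S) enantiomer is taken through steps 4 and 5 with a short acid contact. Acetal 9 is then the only acetal formed, and the hydrobenzoin serves as protecting group and as a check of enantiopurity.
- This detour makes no new compound (F0).

**Further compounds**

F1 | step 16 | ent-drimenyl iodide, (1R,4aR,8aR)-1-(iodomethyl)-2,5,5,8a-tetramethyl-1,4,4a,5,6,7,8,8a-octahydronaphthalene | IC[C@@H]1C(C)=CC[C@@H]2C(C)(C)CCC[C@@]12C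
F2 | step 16 | ent-drimenyllithium | [Li]C[C@@H]1C(C)=CC[C@@H]2C(C)(C)CCC[C@@]12C
F3 | step 16 | C7 carbinol, methyl (2S)-2-[(3S,6R)-6-{1-hydroxy-2-[(1R,4aR,8aR)-2,5,5,8a-tetramethyl-1,4,4a,5,6,7,8,8a-octahydronaphthalen-1-yl]ethyl}-6-methyl-1,2-dioxan-3-yl]propanoate, epimers at C7 | COC(=O)[C@@H](C)[C@@H]1CC[C@](C)(C(O)C[C@@H]2C(C)=CC[C@@H]3C(C)(C)CCC[C@@]23C)OO1
F0 | step 6 | none | none
F0 | step 5 | none | none
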